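## Structural features

The target is a 4-aryl-1-tetralone. Ring B (C1, C2, C3, C4, C4a, C8a) is a cyclohexanone fused through C4a–C8a to a catechol ring with hydroxyl groups on C7 and C8, so the C8 hydroxyl stands next to the carbonyl-bearing fusion carbon C8a. C4 is bonded to C1' of a naphthalene that carries a free hydroxyl on C4' (para to the junction) and a methoxy group on C8' (peri to the junction). C4 is the only stereocentre; it is (S), doubly benzylic, and has no stereogenic neighbour from which its configuration could be relayed. The fragile parts are the free catechol and the 4-hydroxynaphthyl group (easily oxidised), the aryl ketone (reducible under forcing hydrogenation), and C4–H itself, which is the gamma hydrogen of an ortho-alkyl aryl ketone and can be scrambled by photoenolisation. The real difficulty is twofold: two electron-rich arenes must be joined through one crowded sp3 carbon with absolute control, and the carbonyl must sit on C8a, ortho to oxygen and flanked on both sides, where an electrophilic acylation of a catechol ether would not go. The feature used is that C1 and C4 are both benzylic and attached to the neighbouring ring carbons C8a and C4a. They are therefore the two ends of an ortho-quinodimethane, which can be generated from a formyl carbon on C8a and a diarylmethane CH2 on C4a, with C2 and C3 coming from a two-carbon dienophile.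

## Logic of the disconnections

19 is traced back to 18 by cutting three O–C bonds of protecting groups: the benzyl ether on O4' and the two O–C bonds of a diphenylmethylene ketal spanning O7 and O8. The cut comes last because the free phenols are the most oxidation-prone groups, and both masks fall in one neutral hydrogenolysis. The forward step must spare the aryl ketone and the C4–aryl bonds.

18 is traced back to 17 by putting a methoxycarbonyl group on C2, and 17 to 16 by reducing C1=O to the carbinol. Both groups are marks left by a cycloaddition. Of the three stereocentres of 16 only C4 is kept, so their removal costs two steps but no selectivity. The forward steps must not touch C4–H.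

16 is cut at C1–C2 and C3–C4, the retron of a Diels–Alder reaction whose diene runs from C1 through C8a and C4a to C4. This removes ring B and all three stereocentres at once and leads to an achiral precursor, 13, and a commodity dienophile, 14. The diene 15 is the enol tautomer of 13 and is reached by light. The demands are heavy: hydrogen transfer from the diarylmethane CH2 must compete with energy loss to the naphthalene, 15 must have hydroxyl and naphthyl outward, and a chiral titanium template must choose the face. (This outward geometry is usually called E,E for photoenols; by the sequence rule the enol bond of 15 is Z, because C8 carries oxygen.)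

13 is cut at the bond between C4a and the methylene carbon, as an sp2–sp3 cross-coupling of 4 with 12, made from 11. Cut this way, the formyl group can be carried unprotected, and the bromine of 4 is activated by it. Addition of an aryllithium to 9 followed by ionic deoxygenation was set aside: the acetal needed to mask the formyl group would stand ortho to the carbinol and would either capture the diarylmethyl cation or be reduced by the silane. The forward step needs a benzylic zinc reagent from an easily ionised chloride and a coupling faster than carbonyl addition.

4 is traced back through 3 and 2 to 1 by cutting the ketal, restoring two methyl ethers and cutting C–Br. Bromine is introduced on 1 because the regiochemistry is dependable there: the methoxy group next to the formyl group is twisted out of conjugation, and the other directs para, to the carbon that becomes C4a. The methyl ethers are then exchanged for the ketal for three reasons: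
- A benzyl ether on O8 would hold benzylic C–H bonds within reach of the excited formyl oxygen in step 10 (1,6-hydrogen transfer, the known photocyclisation of ortho-benzyloxy aryl carbonyl compounds).
- It would be an activated benzyl ether ortho to the ketone under the chloride of step 12.
- Methyl ethers could not be removed at the end without losing the naphthyl methoxy group.

The price is one step more than a direct dibenzylation.

11 is traced back by functional-group changes to 9, 9 by an O–benzyl cut to 8, 8 by restoring an O–methyl bond to 7, and 7 by cutting the formyl C–C bond to 5 (through 6). The order is regiochemical. 5 is centrosymmetric, so formylation para to either methoxy group gives the same compound, with the new carbon peri to the other methoxy group. The formyl group then tells the two methoxy groups apart, because only the one para to it is a vinylogous ester. This replaces a longer sequence from a naphthoquinone that needs two selective operations on a hydroquinone. The demand is a nucleophilic demethylation that stops after the activated methyl group.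

## Other disconnections considered

Alternative 1: The cut is at C4a–C8a and C7–C8, inside the catechol ring and at the fusion bond of ring B; the precursor is A2 and the product of the key step is A1.
- **Forward step.** An intramolecular Diels–Alder reaction of a furan with an ethoxy-ynone in (6S)-6-[4-(benzyloxy)-8-methoxynaphthalen-1-yl]-1-ethoxy-6-(furan-2-yl)hex-1-yn-3-one (A2), thermally or with Me2AlCl. The furan supplies C4a, C5, C6, C7 and the oxygen on C7; the alkyne supplies C8a and C8. The oxygen-bridged adduct should open at C4a–O (the cation is stabilised by the ethoxy group through C8a=C8) and lose the proton on C7, giving (4S)-4-[4-(benzyloxy)-8-methoxynaphthalen-1-yl]-8-ethoxy-7-hydroxy-3,4-dihydronaphthalen-1(2H)-one (A1).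
- **In its favour.** The 7,8-dioxygenation and the carbonyl on crowded C8a are written into the connectivity of A2, two rings close in one operation, no light is needed, and the naphthalene is a bystander. On these structural and mechanistic points it is the better plan, since the chosen route depends on an excited state that the naphthalene can quench.
- **Against it here.** The key step creates no stereocentre. C4 of A2 must be set beforehand in a separate asymmetric step (for instance a conjugate addition with Rh(acac)(C2H4)2 and a chiral diphosphine). It must then be carried, as a carbon benzylic to a furan and to the naphthalene, through the making of the moisture-sensitive alkoxy-ynone terminus of A2 and through a Lewis-acid or hot step where ionisation or furan decomposition threatens. The ethyl ether on O8 of A1 also needs a chelation-controlled cleavage besides the debenzylation.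
- **Comparison.** After the key step the plans are about equal (two deprotections against three steps), and A2 would take roughly as many linear steps as 13, so step economy is a draw. The chosen plan is preferred because it forms ring B and fixes C4 in the same step from an achiral precursor.

Alternative 2: The cut is at C8–C8a and C5–C4a, so the catechol ring except its two fusion carbons comes from a diene; the partners are A4 and A5 and the product of the key step is A3.
- **Forward step.** 1-Methoxy-1,2-bis(trimethylsilyloxy)buta-1,3-diene (A5) would add to the C8a=C4a double bond of (4R)-4-[4-(benzyloxy)-8-methoxynaphthalen-1-yl]-2-(phenylsulfinyl)cyclohex-2-en-1-one (A4), its unsubstituted terminus bonding to the beta carbon C4a. Syn-elimination of the sulfinyl group and loss of the methoxy group together with one trimethylsilyl group would aromatise the new ring, and aqueous work-up would give (4S)-4-[4-(benzyloxy)-8-methoxynaphthalen-1-yl]-7,8-dihydroxy-3,4-dihydronaphthalen-1(2H)-one (A3).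
- **In its favour.** Regiochemistry follows from the polarity of both partners, no stereochemistry is at stake in the cycloaddition because every new sp3 centre is erased, and A3 is one hydrogenolysis from the target. That end-game is shorter and cleaner than the three steps of the chosen route; on this point alternative 2 is the better plan.
- **Against it here.** C4 must be installed early, by desymmetrising the prochiral saturated ketone from which A4 is made. It then sits in A4 as the gamma carbon of an enone, allylic and benzylic at once, where dienolisation under the sulfenylation, elimination or silyl-transfer conditions would erase it. The reacting beta carbon lies next to the peri-substituted naphthyl group, and A5 is a hydrolytically fragile ketene acetal made for the purpose.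
- **Comparison.** Both plans rest on a [4+2] cycloaddition. The alternative's thermal, polarised one carries less uncertainty in the bond-forming event (its equal or better there); total step count is about equal. The chosen plan is preferred because it creates C4 late and never exposes it to base while activated.

Alternative 3: The cut is at C2–C3 and C4–C1', the most convergent of the four; the bromoketone A7 and the boronic acid A8 are joined to give A6.
- **Forward step.** Cu(MeCN)4PF6 with a chiral bis(oxazoline) would abstract bromine from 1-[2,3-bis(benzyloxy)-6-ethenylphenyl]-2-bromoethan-1-one (A7). The C2 radical made from A7 would add to the terminal carbon C3 of its ortho vinyl group (6-endo, closing ring B).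
- **Relay.** The benzylic C4 radical would then be captured by the copper-bound naphthyl group from [4-(benzyloxy)-8-methoxynaphthalen-1-yl]boronic acid (A8), giving (4S)-7,8-bis(benzyloxy)-4-[4-(benzyloxy)-8-methoxynaphthalen-1-yl]-3,4-dihydronaphthalen-1(2H)-one (A6).
- **In its favour.** A7 is a simple aryl bromomethyl ketone. The two halves are joined, ring B is closed and C4 is set in one step, and A6 needs only a hydrogenolysis. In convergence and step economy this alternative is better than the chosen plan, by an estimated two to three steps.
- **Against it here.** The aryl group to be transferred is a 1-naphthyl with a peri methoxy group, so transmetalation to copper and C–C bond formation at the trivalent copper centre are both hindered, while protodeboronation of electron-rich A8 is not. The radical from A7 must also close 6-endo in preference to 5-exo closure and to simple reduction of the C–Br bond. The enantioselective radical arylation is established mainly for benzylic radicals made by intermolecular addition to styrenes, not for a cyclic radical flanked by a fused ring. A8 also has to come from a naphthalene halogenated at one defined position, which is harder to reach than 9 because no formyl group distinguishes the two oxygen atoms.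
- **Comparison.** Both key steps go beyond close precedent, so they are equals in kind of risk. The alternative puts its uncertainty on the most hindered bond (C4–C1'), formed from A7 and A8 at a secondary radical; the chosen plan makes that connection early, at a CH2 group, by cross-coupling. A6 differs from 18 only in the catechol protection, so both plans meet at the same last step.

Key step: step 10

Assumption: the sense of induction of the titanium TADDOLate with this substrate cannot be read from the structure, so the ligand enantiomer leading to the (1S,2S,4S) series is chosen by trial.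

## Route

Step 1
Reactants: 1 2,3-dimethoxybenzaldehyde
Product: 2 6-bromo-2,3-dimethoxybenzaldehyde
Conditions: NBS (1.1 equiv), DMF, rt, dark
Reagents that add atoms: N-bromosuccinimide, O=C1CCC(=O)N1Br
Why: Electrophilic aromatic bromination; the 3-methoxy group is coplanar and directs para to C6, while the 2-methoxy group, twisted by its two neighbours, donates little towards C5. Any 5-bromo isomer should be removable by crystallisation.

Step 2
Reactants: 2 6-bromo-2,3-dimethoxybenzaldehyde
Product: 3 6-bromo-2,3-dihydroxybenzaldehyde
Conditions: BBr3 (3 equiv), CH2Cl2, −78 °C to rt; then H2O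
Reagents that add atoms: none
Why: Lewis-acid cleavage of aryl methyl ethers; the formyl group is only complexed and returns on hydrolysis, and the aryl bromide is inert.

Step 3
Reactants: 3 6-bromo-2,3-dihydroxybenzaldehyde
Product: 4 5-bromo-2,2-diphenyl-1,3-benzodioxole-4-carbaldehyde
Conditions: Ph2CCl2 (1.3 equiv), K2CO3 (3 equiv), MeCN, 60 °C
Reagents that add atoms: dichlorodiphenylmethane, ClC(Cl)(c1ccccc1)c1ccccc1
Why: Double O-alkylation of a catechol by a gem-dichloride (ketal formation). The ketal ties both oxygens back, leaves no C–H bond within reach of the formyl oxygen, and falls to hydrogenolysis at the end.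

Step 4
Reactants: 5 1,5-dimethoxynaphthalene
Product: 7 4,8-dimethoxy-1-naphthaldehyde, via iminium chloride 6 (not isolated)
Conditions: POCl3 (1.5 equiv), DMF, 0 to 80 °C; then ice-water
Reagents that add atoms: N,N-dimethylformamide, CN(C)C=O (formyl carbon); water, O (formyl oxygen); phosphoryl chloride, O=P(Cl)(Cl)Cl (counter-ion of 6 only)
Why: Vilsmeier–Haack formylation para to a methoxy group; C4 and C8 of the centrosymmetric diether are equivalent, so only one aldehyde can form. The iminium salt 6 deactivates the ring against a second attack.

Step 5
Reactants: 7 4,8-dimethoxy-1-naphthaldehyde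
Product: 8 4-hydroxy-8-methoxy-1-naphthaldehyde
Conditions: NaSEt (2.5 equiv), DMF, 100 °C; then aq. HCl
Reagents that add atoms: none
Why: SN2 demethylation by thiolate; the 4-methoxy group is para to the formyl group, so its naphthoxide is a vinylogous carboxylate and the better leaving group, while the 8-methoxy group is not conjugated with the aldehyde. The naphthoxide formed protects the product from a second cleavage.

Step 6
Reactants: 8 4-hydroxy-8-methoxy-1-naphthaldehyde
Product: 9 4-(benzyloxy)-8-methoxy-1-naphthaldehyde
Conditions: BnBr (1.2 equiv), K2CO3, DMF, rt
Reagents that add atoms: benzyl bromide, BrCc1ccccc1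
Why: Williamson etherification of the acidic 4-naphthol; this benzyl ether is remote from the chromophore of step 10 and leaves in step 13.

Step 7
Reactants: 9 4-(benzyloxy)-8-methoxy-1-naphthaldehyde
Product: 10 [4-(benzyloxy)-8-methoxynaphthalen-1-yl]methanol
Conditions: NaBH4, THF/MeOH, 0 °C
Reagents that add atoms: none
Why: Hydride reduction of an aryl aldehyde; nothing else in 9 is reducible by NaBH4.

Step 8
Reactants: 10 [4-(benzyloxy)-8-methoxynaphthalen-1-yl]methanol
Product: 11 1-(benzyloxy)-4-(chloromethyl)-5-methoxynaphthalene
Conditions: SOCl2 (1.2 equiv), CH2Cl2, 0 °C; crude product used at once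
Reagents that add atoms: thionyl chloride, O=S(Cl)Cl
Why: Chlorodehydroxylation through the chlorosulfite, fast for an electron-rich benzylic alcohol. The chloride ionises easily and is therefore not chromatographed.

Step 9
Reactants: 11 1-(benzyloxy)-4-(chloromethyl)-5-methoxynaphthalene; 4 5-bromo-2,2-diphenyl-1,3-benzodioxole-4-carbaldehyde
Product: 13 5-{[4-(benzyloxy)-8-methoxynaphthalen-1-yl]methyl}-2,2-diphenyl-1,3-benzodioxole-4-carbaldehyde, via benzylzinc chloride 12 (not isolated)
Conditions: Zn dust, LiCl, THF, 0 to 25 °C; solution of 12 transferred from excess zinc; then 4 (0.8 equiv), Pd(OAc)2 (2 mol%), SPhos (4 mol%), THF, 25 °C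
Reagents that add atoms: zinc, [Zn] (retained only in 12)
Why: LiCl-assisted zinc insertion into the benzylic C–Cl bond, then Negishi coupling; the C–Br bond of 4 is activated for oxidative addition by the ortho formyl group. Benzylzinc halides transmetalate to palladium much faster than they add to a hindered, donor-substituted aldehyde.

Step 10
Reactants: 13 5-{[4-(benzyloxy)-8-methoxynaphthalen-1-yl]methyl}-2,2-diphenyl-1,3-benzodioxole-4-carbaldehyde; 14 methyl acrylate
Product: 16 methyl (1S,2S,4S)-4-[4-(benzyloxy)-8-methoxynaphthalen-1-yl]-1-hydroxy-7,8-[(diphenylmethylene)dioxy]-1,2,3,4-tetrahydronaphthalene-2-carboxylate (all-cis), via photoenol 15 (not isolated)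
Conditions: Ti(OiPr)4 (1.5 equiv), TADDOL (1.6 equiv; the enantiomer leading to the drawn configuration), 14 (5 equiv), degassed toluene, 366 nm, 0–20 °C; then aq. work-up
Reagents that add atoms: none
Why: Proposed new method: the closest known reaction type is the titanium-templated photoenolisation/Diels–Alder reaction of ortho-methyl and ortho-alkyl benzaldehydes with acrylates and enones, made enantioselective with TADDOL ligands; a diarylmethane CH2 as the enolising group has not been shown in this templated form. Excitation of the formyl group (n,π*) is followed by 1,5-hydrogen transfer from the doubly benzylic C4–H through a six-membered transition state, and the long-lived dienol 15, with hydroxyl and naphthyl both outward, is held as a titanium dienolate that also binds the carbonyl oxygen of 14. Ring B closes by a concerted suprafacial [4+2] cycloaddition, a six-membered ring formed through the new bonds C3–C4 (nucleophilic terminus C4 to the beta carbon) and C1–C2 (carbinol carbon to the alpha carbon). C1 and C4 are set cis by the out,out geometry of 15, C2 by the endo position of the ester on the titanium bridge, and the absolute sense at all three by the TADDOLate, which blocks one face of the diene. The step needs the ester next to the carbinol, which the titanium bridge and the larger HOMO coefficient at C4 both favour, and an outward naphthyl group, which is secured because an inward aryl group would collide with the C1 terminus. Only C4 is kept in the target, so any exo adduct converges on the same ketone in steps 11 and 12. The ketal offers no hydrogen to the excited carbonyl on its oxygen side, so hydrogen transfer can only come from C4; energy transfer to the naphthalene should lower the quantum efficiency without consuming material, and oxygen is excluded because dienols such as 15 are trapped by it.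

Step 11
Reactants: 16 methyl (1S,2S,4S)-4-[4-(benzyloxy)-8-methoxynaphthalen-1-yl]-1-hydroxy-7,8-[(diphenylmethylene)dioxy]-1,2,3,4-tetrahydronaphthalene-2-carboxylate
Product: 17 methyl (4S)-4-[4-(benzyloxy)-8-methoxynaphthalen-1-yl]-7,8-[(diphenylmethylene)dioxy]-1-oxo-1,2,3,4-tetrahydronaphthalene-2-carboxylate (C2 epimers and enol form)
Conditions: Dess–Martin periodinane (1.5 equiv), NaHCO3, CH2Cl2, 0 °C to rt, dark
Reagents that add atoms: none
Why: Dess–Martin oxidation of a secondary benzylic alcohol to the beta-keto ester under buffered, non-basic conditions that leave C4 untouched. C2 becomes epimerisable, which is of no consequence.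

Step 12
Reactants: 17 methyl (4S)-4-[4-(benzyloxy)-8-methoxynaphthalen-1-yl]-7,8-[(diphenylmethylene)dioxy]-1-oxo-1,2,3,4-tetrahydronaphthalene-2-carboxylate
Product: 18 (4S)-4-[4-(benzyloxy)-8-methoxynaphthalen-1-yl]-7,8-[(diphenylmethylene)dioxy]-3,4-dihydronaphthalen-1(2H)-one
Conditions: LiCl (3 equiv), DMSO/H2O, 130 °C, argon, dark
Reagents that add atoms: none
Why: Krapcho dealkoxycarbonylation: chloride attacks the ester methyl group, the beta-keto carboxylate loses CO2 and the enolate is protonated by water. The ketal carbon cannot undergo SN2 attack, C4 is not acidic under these neutral conditions, and light is excluded because 18 is itself an ortho-alkyl aryl ketone that could photoenolise and scramble C4.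

Step 13
Reactants: 18 (4S)-4-[4-(benzyloxy)-8-methoxynaphthalen-1-yl]-7,8-[(diphenylmethylene)dioxy]-3,4-dihydronaphthalen-1(2H)-one
Product: 19 (4S)-7,8-dihydroxy-4-(4-hydroxy-8-methoxynaphthalen-1-yl)-3,4-dihydronaphthalen-1(2H)-one
Conditions: H2 (1 atm), 10 % palladium on carbon, EtOAc/MeOH, rt, dark; filtration under argon
Reagents that add atoms: none
Why: Hydrogenolysis of the benzyl ether and the diphenylmethylene ketal. The ketone, deactivated by the hydrogen bond from the new 8-OH, and the C4–aryl bonds should survive at one atmosphere if the reaction is stopped at full deprotection.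

## Compound list

1 | 2,3-dimethoxybenzaldehyde | COc1cccc(C=O)c1OC | starting material
2 | 6-bromo-2,3-dimethoxybenzaldehyde | COc1ccc(Br)c(C=O)c1OC | intermediate
3 | 6-bromo-2,3-dihydroxybenzaldehyde | Oc1ccc(Br)c(C=O)c1O | intermediate
4 | 5-bromo-2,2-diphenyl-1,3-benzodioxole-4-carbaldehyde | O=Cc1c(Br)ccc2OC(c3ccccc3)(c3ccccc3)Oc12 | intermediate
5 | 1,5-dimethoxynaphthalene | COc1cccc2c(OC)cccc12 | starting material
6 | [(4,8-dimethoxynaphthalen-1-yl)methylidene]dimethyliminium chloride (formed in the flask, not isolated) | C[N+](C)=Cc1ccc(OC)c2cccc(OC)c12.[Cl-] | intermediate
7 | 4,8-dimethoxy-1-naphthaldehyde | COc1ccc(C=O)c2c(OC)cccc12 | intermediate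
8 | 4-hydroxy-8-methoxy-1-naphthaldehyde | COc1cccc2c(O)ccc(C=O)c12 | intermediate
9 | 4-(benzyloxy)-8-methoxy-1-naphthaldehyde | COc1cccc2c(OCc3ccccc3)ccc(C=O)c12 | intermediate
10 | [4-(benzyloxy)-8-methoxynaphthalen-1-yl]methanol | COc1cccc2c(OCc3ccccc3)ccc(CO)c12 | intermediate
11 | 1-(benzyloxy)-4-(chloromethyl)-5-methoxynaphthalene | COc1cccc2c(OCc3ccccc3)ccc(CCl)c12 | intermediate
12 | {[4-(benzyloxy)-8-methoxynaphthalen-1-yl]methyl}zinc chloride (formed in the flask, not isolated) | COc1cccc2c(OCc3ccccc3)ccc(C[Zn]Cl)c12 | intermediate
13 | 5-{[4-(benzyloxy)-8-methoxynaphthalen-1-yl]methyl}-2,2-diphenyl-1,3-benzodioxole-4-carbaldehyde | O=Cc1c(Cc2ccc(OCc3ccccc3)c3cccc(OC)c23)ccc2OC(c3ccccc3)(c3ccccc3)Oc12 | intermediate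
14 | methyl acrylate | C=CC(=O)OC | starting material
15 | 5-{[4-(benzyloxy)-8-methoxynaphthalen-1-yl]methylidene}-4-(hydroxymethylidene)-2,2-diphenyl-4,5-dihydro-1,3-benzodioxole, hydroxyl and naphthyl both outward (Z at the enol bond, E at the naphthylmethylidene bond; formed in the flask, not isolated) | O/C=C1\C2=C(C=C/C1=C\c1ccc(OCc3ccccc3)c3cccc(OC)c13)OC(c1ccccc1)(c1ccccc1)O2 | intermediate
16 | methyl (1S,2S,4S)-4-[4-(benzyloxy)-8-methoxynaphthalen-1-yl]-1-hydroxy-7,8-[(diphenylmethylene)dioxy]-1,2,3,4-tetrahydronaphthalene-2-carboxylate (all-cis) | COc1cccc2c(OCc3ccccc3)ccc([C@@H]3C[C@H](C(=O)OC)[C@H](O)c4c3ccc6OC(c5ccccc5)(c5ccccc5)Oc46)c12 | intermediate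
17 | methyl (4S)-4-[4-(benzyloxy)-8-methoxynaphthalen-1-yl]-7,8-[(diphenylmethylene)dioxy]-1-oxo-1,2,3,4-tetrahydronaphthalene-2-carboxylate (C2 not defined) | COc1cccc2c(OCc3ccccc3)ccc([C@@H]3CC(C(=O)OC)C(=O)c4c3ccc6OC(c5ccccc5)(c5ccccc5)Oc46)c12 | intermediate
18 | (4S)-4-[4-(benzyloxy)-8-methoxynaphthalen-1-yl]-7,8-[(diphenylmethylene)dioxy]-3,4-dihydronaphthalen-1(2H)-one | COc1cccc2c(OCc3ccccc3)ccc([C@@H]3CCC(=O)c4c3ccc6OC(c5ccccc5)(c5ccccc5)Oc46)c12 | intermediate
19 | (4S)-7,8-dihydroxy-4-(4-hydroxy-8-methoxynaphthalen-1-yl)-3,4-dihydronaphthalen-1(2H)-one | COc1cccc2c(O)ccc([C@@H]3CCC(=O)c4c3ccc(O)c4O)c12 | target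

## Step count and least certain steps

Total step count: 13. Longest linear sequence: 10 steps (steps 4 to 13, from 5 to 19).

**Step 10 (key step).**
- What may go wrong: quenching of the excited aldehyde by energy or electron transfer to the naphthalene, so that enolisation is inefficient and slower photoreactions take over; reketonisation of the dienol outrunning a slow cycloaddition at the hindered C4 terminus; poor facial selectivity of the template.
- Fallback (known chemistry, no light), setting out from 4 and 11:
  - 4 is oxidised (NaClO2, NaH2PO4, 2-methyl-2-butene) to 5-bromo-2,2-diphenyl-1,3-benzodioxole-4-carboxylic acid F1 and esterified (MeI, K2CO3) to methyl 5-bromo-2,2-diphenyl-1,3-benzodioxole-4-carboxylate F2.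
  - Negishi coupling of F2 with 12 (from 11 as in step 9) gives methyl 5-{[4-(benzyloxy)-8-methoxynaphthalen-1-yl]methyl}-2,2-diphenyl-1,3-benzodioxole-4-carboxylate F3.
  - LiN(iPr)2 in THF at −78 °C removes a proton from the doubly benzylic CH2 (lateral lithiation of an ortho-toluate type). The anion adds to 14 (Michael addition) and closes by Dieckmann condensation to the racemic beta-keto ester, methyl 4-[4-(benzyloxy)-8-methoxynaphthalen-1-yl]-7,8-[(diphenylmethylene)dioxy]-1-oxo-1,2,3,4-tetrahydronaphthalene-2-carboxylate F4.
  - Krapcho dealkoxycarbonylation gives racemic 4-[4-(benzyloxy)-8-methoxynaphthalen-1-yl]-7,8-[(diphenylmethylene)dioxy]-3,4-dihydronaphthalen-1(2H)-one F5.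
  - F5 is resolved by preparative chromatography on a chiral stationary phase into 18 and its (4R)-enantiomer F6. The fallback comes back to the route at 18, at the cost of half the material.

**Step 9.**
- What may go wrong: homocoupling or solvolysis of the labile chloride during zinc insertion; addition of the benzylzinc reagent to the formyl group competing with transmetalation.
- Fallback with reversed polarity, setting out from 4: Miyaura borylation (B2pin2, Pd(dppf)Cl2, KOAc, dioxane, 80 °C) gives 2,2-diphenyl-5-(4,4,5,5-tetramethyl-1,3,2-dioxaborolan-2-yl)-1,3-benzodioxole-4-carbaldehyde F7. Suzuki–Miyaura coupling of F7 with 11 (Pd(PPh3)4, K3PO4, toluene/H2O, 60 °C) comes back to the route at 13.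

**Step 5.**
- What may go wrong: incomplete discrimination between the two methoxy groups, or thiolate attack on the formyl group.
- Fallback that differentiates by acidity, setting out from 7: BBr3 gives 4,8-dihydroxy-1-naphthaldehyde F8. Benzylation with one equivalent of BnBr and KHCO3 in DMF should occur on the more acidic 4-hydroxyl (para to the formyl group; the 8-hydroxyl is hydrogen-bonded to it), giving 4-(benzyloxy)-8-hydroxy-1-naphthaldehyde F9. Methylation (MeI, K2CO3, acetone) comes back to the route at 9.

**Step 13.**
- What may go wrong: over-reduction of the aryl ketone, slow cleavage of the ketal, or air oxidation of the catechol and naphthol on the catalyst during filtration.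
- Fallback without hydrogen, setting out from 18: BCl3 with pentamethylbenzene as cation scavenger in CH2Cl2 at −78 °C cleaves the benzyl ether and opens the ketal, and comes back to the route at 19. No new compound is made (F0).

## Further compounds

F1 | step 10 | 5-bromo-2,2-diphenyl-1,3-benzodioxole-4-carboxylic acid | OC(=O)c1c(Br)ccc2OC(c3ccccc3)(c3ccccc3)Oc12
F2 | step 10 | methyl 5-bromo-2,2-diphenyl-1,3-benzodioxole-4-carboxylate | COC(=O)c1c(Br)ccc2OC(c3ccccc3)(c3ccccc3)Oc12
F3 | step 10 | methyl 5-{[4-(benzyloxy)-8-methoxynaphthalen-1-yl]methyl}-2,2-diphenyl-1,3-benzodioxole-4-carboxylate | COC(=O)c1c(Cc2ccc(OCc3ccccc3)c3cccc(OC)c23)ccc2OC(c3ccccc3)(c3ccccc3)Oc12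
F4 | step 10 | racemic methyl 4-[4-(benzyloxy)-8-methoxynaphthalen-1-yl]-7,8-[(diphenylmethylene)dioxy]-1-oxo-1,2,3,4-tetrahydronaphthalene-2-carboxylate | COc1cccc2c(OCc3ccccc3)ccc(C3CC(C(=O)OC)C(=O)c4c3ccc6OC(c5ccccc5)(c5ccccc5)Oc46)c12
F5 | step 10 | racemic 4-[4-(benzyloxy)-8-methoxynaphthalen-1-yl]-7,8-[(diphenylmethylene)dioxy]-3,4-dihydronaphthalen-1(2H)-one | COc1cccc2c(OCc3ccccc3)ccc(C3CCC(=O)c4c3ccc6OC(c5ccccc5)(c5ccccc5)Oc46)c12
F6 | step 10 | (4R)-4-[4-(benzyloxy)-8-methoxynaphthalen-1-yl]-7,8-[(diphenylmethylene)dioxy]-3,4-dihydronaphthalen-1(2H)-one | COc1cccc2c(OCc3ccccc3)ccc([C@H]3CCC(=O)c4c3ccc6OC(c5ccccc5)(c5ccccc5)Oc46)c12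
F7 | step 9 | 2,2-diphenyl-5-(4,4,5,5-tetramethyl-1,3,2-dioxaborolan-2-yl)-1,3-benzodioxole-4-carbaldehyde | O=Cc1c(B2OC(C)(C)C(C)(C)O2)ccc2OC(c3ccccc3)(c3ccccc3)Oc12
F8 | step 5 | 4,8-dihydroxy-1-naphthaldehyde | O=Cc1ccc(O)c2cccc(O)c12
F9 | step 5 | 4-(benzyloxy)-8-hydroxy-1-naphthaldehyde | O=Cc1ccc(OCc3ccccc3)c2cccc(O)c12
F0 | step 13 | none | none
A1 | alternative 1 | (4S)-4-[4-(benzyloxy)-8-methoxynaphthalen-1-yl]-8-ethoxy-7-hydroxy-3,4-dihydronaphthalen-1(2H)-one | COc1cccc2c(OCc3ccccc3)ccc([C@@H]3CCC(=O)c4c3ccc(O)c4OCC)c12
A2 | alternative 1 | (6S)-6-[4-(benzyloxy)-8-methoxynaphthalen-1-yl]-1-ethoxy-6-(furan-2-yl)hex-1-yn-3-one | COc1cccc2c(OCc3ccccc3)ccc([C@@H](c3ccco3)CCC(=O)C#COCC)c12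
A3 | alternative 2 | (4S)-4-[4-(benzyloxy)-8-methoxynaphthalen-1-yl]-7,8-dihydroxy-3,4-dihydronaphthalen-1(2H)-one | COc1cccc2c(OCc3ccccc3)ccc([C@@H]3CCC(=O)c4c3ccc(O)c4O)c12
A4 | alternative 2 | (4R)-4-[4-(benzyloxy)-8-methoxynaphthalen-1-yl]-2-(phenylsulfinyl)cyclohex-2-en-1-one (configuration at sulfur not defined) | COc1cccc2c(OCc3ccccc3)ccc([C@@H]3CCC(=O)C(S(=O)c4ccccc4)=C3)c12
A5 | alternative 2 | 1-methoxy-1,2-bis(trimethylsilyloxy)buta-1,3-diene (geometry of the C1=C2 bond not defined) | COC(O[Si](C)(C)C)=C(O[Si](C)(C)C)C=C
A6 | alternative 3 | (4S)-7,8-bis(benzyloxy)-4-[4-(benzyloxy)-8-methoxynaphthalen-1-yl]-3,4-dihydronaphthalen-1(2H)-one | COc1cccc2c(OCc3ccccc3)ccc([C@@H]3CCC(=O)c4c3ccc(OCc5ccccc5)c4OCc5ccccc5)c12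
A7 | alternative 3 | 1-[2,3-bis(benzyloxy)-6-ethenylphenyl]-2-bromoethan-1-one | C=Cc1ccc(OCc2ccccc2)c(OCc2ccccc2)c1C(=O)CBr
A8 | alternative 3 | [4-(benzyloxy)-8-methoxynaphthalen-1-yl]boronic acid | COc1cccc2c(OCc3ccccc3)ccc(B(O)O)c12
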